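If a repeat of these runs is to end with left-handed product above the half of the charge that was left-handed substrate, right-handed substrate has to be carried over by racemization catalyst, so c(racemization catalyst) outside the idle complex is the thing to watch.

| setting | south-east | east | epsilon | alpha |
|---|---|---|---|---|
| left-handed substrate | 0.18 M | 0.18 M | 0.18 M | 0.18 M |
| right-handed substrate | 0.18 M | 0.18 M | 0.18 M | 0.18 M |
| partner | 2.5 equiv | 2.5 equiv | 2.50 equiv | 2.50 equiv |
| free catalyst | 0.2 mol% | 0.2 mol% | 0.2 mol% | 0.2 mol% |
| racemization catalyst | 0.05 mol% | 0.05 mol% | 0.05 mol% | 0.05 mol% |
| added ligand | 52 µM | 63 µM | 58 µM | 87 µM |
| remark | run made earlier | run made earlier |  |  |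
| time |  |  | 8.0 min | 8.0 min |

| south-east: time / min | south-east: left-handed product / % | east: time / min | east: left-handed product / % |
|---|---|---|---|
| 0.667 | 45.8 | 0.667 | 43.7 |
| 1.00 | 55.3 | 1.00 | 52.1 |
| 2.00 | 71.8 | 2.00 | 69.4 |
| 3.00 | 80.8 | 3.00 | 78.2 |
| 5.00 | 88.4 | 5.00 | 87.1 |
| 8.00 | 94.4 | 8.00 | 92.6 |

(readings scatter by 0.5 percentage points)

- free catalyst is single-handed; left-handed substrate and right-handed substrate are mirror images of each other, charged as a racemate, each of them at the stated concentration
- what was read earlier has a scatter of 0.5 percentage points, one standard deviation
- steps thought possible: partner + free catalyst + left-handed substrate -> free catalyst + left-handed product; partner + free catalyst + right-handed substrate -> free catalyst + right-handed product; racemization catalyst + added ligand <-> idle complex; left-handed substrate + racemization catalyst <-> right-handed substrate + racemization catalyst; racemization catalyst -> spent catalyst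

- which of the two there is more of at the end, epsilon (right-handed product / left-handed product)
- which of the two there is more of at the end, alpha (right-handed product / left-handed product)
- how much left-handed product is there at the end, in percent of the left-handed substrate and right-handed substrate together charged: epsilon
- how much left-handed product is there at the end, in percent of the left-handed substrate and right-handed substrate together charged: alpha

The loading on left-handed substrate gives 90.0 µM of racemization catalyst. In epsilon, 58 µM of added ligand leaves 32.0 µM. This is the margin, racemization catalyst charged minus added ligand, which equals c(racemization catalyst) if binding is tight. The south-east run has a margin of 38.0 µM, the east run 27.0 µM, and alpha 3.00 µM.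

In the first instants, free catalyst couples left-handed substrate with partner, and the south-east run reads 45.8% left-handed product at 0.667 min. By 1.00 min it reads 55.3%, more than half of the charge, so racemization is already delivering. The tail follows. Left-handed product need not climb to full conversion, because some material leaves as right-handed product, so the tail is read from the evenly spaced readings at 2.00 min, 5.00 min and 8.00 min, whose two rises give a constant without any assumed final level. Taking the approach as a single exponential (pseudo-first-order), that constant reads 0.339 min⁻¹ in the south-east run and 0.390 min⁻¹ in the east run. Each is a reading carrying the scatter of 0.5 percentage points, and the east value comes out higher although the east run has the smaller margin.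

My own reckoning starts from epsilon, whose margin lies between those of the two runs, so interpolating in added ligand gives 93.4%. Alpha's margin lies outside them. Scaling the south-east constant by the margin gives 0.0268 min⁻¹. If half of the charge waits as right-handed substrate and converts at that pace, alpha reaches about 59.6%, with binding taken as complete.

The forecast names left-handed product for epsilon and left-handed product for alpha as the larger product, with 93.5% and 89%: “Alpha at 87 µM retains about 73–75% of the south-east racemization rate, giving about 89%.” For alpha, it and my reckoning differ.

The flask gives left-handed product as the larger product in epsilon and left-handed product in alpha, with 93.2% and 80.0% left-handed product.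

    partner + free catalyst + left-handed substrate → free catalyst + left-handed product (k = 328 M⁻² s⁻¹)
    partner + free catalyst + right-handed substrate → free catalyst + right-handed product (k = 6.46 M⁻² s⁻¹)
    racemization catalyst + added ligand ⇌ idle complex (K = 3.20 × 10⁶ M⁻¹, k = 7090 M⁻¹ s⁻¹)
    left-handed substrate + racemization catalyst ⇌ right-handed substrate + racemization catalyst, rate k4*[racemization catalyst]*[left-handed substrate] forward; the back reaction follows from the equilibrium constant (k = 454 M⁻¹ s⁻¹)
    racemization catalyst → spent catalyst (k = 1.70 × 10⁻⁵ s⁻¹)

In epsilon the margin is 35.6% of the racemization catalyst charged and 35.9% stands as racemization catalyst at 8.00 min; at 0.722 min left-handed substrate has a half-life of 0.78 min by the forward racemization step alone, longer than the 0.35 min by coupling. In alpha the margin is 3.33% of that charge while 7.53% stands as racemization catalyst, which stretches epsilon's 0.79 min racemization half-life to 3.77 min, and at 8.00 min alpha still holds 11.5% right-handed substrate.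

(All runs are simulated for substances that don't exist; the scatter is artificial.)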